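The O1–C2(ring B)–C3 unit fused to ring A is read as a ring-contracted flavanone, and ring C is attached last at C3 by decarboxylative arylation. The key step takes a (2S)-flavanone in which O1, C2 with ring B and the oxygenated, alkylated ring A are already in place. In one operation it shifts the ring A carbon from the carbonyl carbon to C3 (new C3–C3a bond), contracts the pyranone to the dihydrofuran, sets C3 trans to ring B and leaves the old C4 as a methyl ester handle. The precursor carries ring B as a bis-tosylate so that ring B neither migrates nor ionises at C2.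

Key step: step 8

Design remark: from step 4 to step 13 ring B is carried as its bis(4-methylbenzenesulfonate) and not as methyl ethers. An electron-rich 2,4-dialkoxyphenyl group at C2 would be the best migrating group in the key step, would itself be open to attack by trivalent iodine, and would make the C2–O1 bond acid-labile.

Assumption: the sense of induction in step 7 cannot be assigned with confidence for this flavone. The antipode of DTBM-SEGPHOS that delivers hydride to the Re face of C2 is to be chosen in a small-scale test; (S) is written as the working choice.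

Step 1
Reactants: 1 (E)-3,4',5-trimethoxystilbene
Product: 2 1,3-dimethoxy-5-[2-(4-methoxyphenyl)ethyl]benzene
Conditions: H2 (1 atm), 10% Pd/C, EtOAc, rt
Reagents that add atoms: none
Why: Heterogeneous catalytic hydrogenation saturates the stilbene C=C bond at ambient pressure, and aryl methyl ethers are inert to it.

Step 2
Reactants: 2 1,3-dimethoxy-5-[2-(4-methoxyphenyl)ethyl]benzene
Product: 4 1-{2,6-dimethoxy-4-[2-(4-methoxyphenyl)ethyl]phenyl}ethan-1-one, via aryllithium 3 (not isolated)
Conditions: n-BuLi (1.1 equiv), THF, 0 °C to rt; then MeC(O)N(OMe)Me, −78 °C to rt; aq. NH4Cl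
Reagents that add atoms: N-methoxy-N-methylacetamide, CC(=O)N(C)OC
Why: Directed ortho-metalation occurs at the ring carbon flanked by both methoxy groups, and the Weinreb ketone synthesis acylates the aryllithium once, which places the acetyl group para to the side chain as ring A requires.

Step 3
Reactants: 4 1-{2,6-dimethoxy-4-[2-(4-methoxyphenyl)ethyl]phenyl}ethan-1-one
Product: 5 1-{2-hydroxy-6-methoxy-4-[2-(4-methoxyphenyl)ethyl]phenyl}ethan-1-one
Conditions: BCl3 (1.1 equiv), CH2Cl2, −78 to 0 °C; then H2O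
Reagents that add atoms: none
Why: Chelation-controlled Lewis-acid ether cleavage removes only a methyl ether that can close a six-membered boron chelate with the carbonyl; the resulting chelate deactivates the second ortho ether, and the distant anisole is untouched at this temperature.

Step 4
Reactants: 6 2,4-dihydroxybenzaldehyde
Product: 7 4-formyl-1,3-phenylene bis(4-methylbenzenesulfonate)
Conditions: TsCl (2.3 equiv), Et3N, DMAP (cat.), CH2Cl2, 0 °C to rt
Reagents that add atoms: 4-methylbenzenesulfonyl chloride, Cc1ccc(cc1)S(Cl)(=O)=O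
Why: DMAP-catalysed O-sulfonylation converts both phenols into tosylates, which make ring B electron-poor and are stable to acid, oxidants, hydride and organozinc reagents.

Step 5
Reactants: 5 1-{2-hydroxy-6-methoxy-4-[2-(4-methoxyphenyl)ethyl]phenyl}ethan-1-one; 7 4-formyl-1,3-phenylene bis(4-methylbenzenesulfonate)
Product: 9 4-[(E)-3-{2-hydroxy-6-methoxy-4-[2-(4-methoxyphenyl)ethyl]phenyl}-3-oxoprop-1-en-1-yl]-1,3-phenylene bis(4-methylbenzenesulfonate), via boron difluoride chelate 8 (not isolated)
Conditions: BF3·OEt2 (3 equiv), 1,4-dioxane, rt; then aq. NaHCO3, MeOH/THF, 40 °C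
Reagents that add atoms: none
Why: In this Lewis-acid-mediated Claisen–Schmidt condensation boron ties the phenol and carbonyl oxygens together, so the ketone enolises and condenses with the electron-poor aldehyde but cannot cyclise, and the base-labile aryl tosylates never meet hydroxide.

Step 6
Reactants: 9 the (E)-chalcone from step 5
Product: 10 4-{5-methoxy-7-[2-(4-methoxyphenyl)ethyl]-4-oxo-4H-chromen-2-yl}-1,3-phenylene bis(4-methylbenzenesulfonate)
Conditions: I2 (0.1 equiv), DMSO, 130 °C
Reagents that add atoms: none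
Why: Iodine/DMSO oxidative cyclisation of a 2'-hydroxychalcone (oxa-Michael closure, α-iodination, loss of HI, Kornblum-type reoxidation of iodide by DMSO) is a standard flavone synthesis and tolerates sulfonates and methyl ethers.

Step 7
Reactants: 10 the flavone from step 6
Product: 12 4-{(2S)-5-methoxy-7-[2-(4-methoxyphenyl)ethyl]-4-oxochroman-2-yl}-1,3-phenylene bis(4-methylbenzenesulfonate), via silyl enol ether 11 (not isolated)
Conditions: Cu(OAc)2 (5 mol%), (S)-DTBM-SEGPHOS (5.5 mol%), (EtO)2MeSiH, toluene, 0 °C to rt; then 1 M HCl, THF, 0 °C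
Reagents that add atoms: none
Why: In this asymmetric conjugate reduction the bisphosphine-bound monovalent copper hydride adds hydride to the Re face of C2 of the chromone enone under ligand control, which sets (2S); silylation of the copper enolate prevents over-reduction and β-elimination of the phenoxide before mild hydrolysis.

Step 8
Reactants: 12 the (2S)-flavanone from step 7
Product: 16 methyl (2S,3S)-2-[2,4-bis(tosyloxy)phenyl]-4-methoxy-6-[2-(4-methoxyphenyl)ethyl]-2,3-dihydro-1-benzofuran-3-carboxylate (2,3-trans), via methyl enol ether 13 (not isolated), via iodanyl ketal 14 (not isolated), via orthoester 15 (not isolated)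
Conditions: PhI(OAc)2 (1.15 equiv), conc. H2SO4 (0.5 equiv), HC(OMe)3, 0 °C to rt; then H2O
Reagents that add atoms: trimethyl orthoformate, COC(OC)OC; water, O
Why: Acid and orthoformate turn ketone 12 into methyl enol ether 13, which attacks the trivalent iodine of PhI(OAc)2 through C3 on the face opposite ring B, and methanol capture gives ketal 14 with iodine and ring B both equatorial. The C4–C4a bond then lies antiperiplanar to the C3–I bond, so the ring A carbon shifts from C4 to C3 with inversion as iodobenzene leaves; this is a semipinacol-type oxidative 1,2-aryl shift, the reaction type of the known PhI(OAc)2 or Tl(NO3)3 ring contraction of flavanones in trimethyl orthoformate, and the dimethoxycarbenium ion is held as orthoester 15 until aqueous work-up releases the methyl ester. The five-membered ring is closed by contraction through a bridged, phenonium-like transition state that forms C3–C3a inside the existing ring, not by an end-to-end cyclisation. The new C3 centre is controlled by C2: anti iodination followed by invertive migration places the ester trans to ring B, which is also the more stable epimer. The step needs ring A to migrate in preference to ring B (isoflavone), to hydride loss (flavone 10) and to ionisation of the C2–O1 bond (racemisation). The ortho-substituted ring B is locked equatorial, and its two sulfonate esters lower its migratory aptitude and its ability to stabilise positive charge at C2, while ring A keeps its donating methoxy group.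

Step 9
Reactants: 16 the trans methyl ester from step 8
Product: 17 (2S,3S)-2-[2,4-bis(tosyloxy)phenyl]-4-methoxy-6-[2-(4-methoxyphenyl)ethyl]-2,3-dihydro-1-benzofuran-3-carboxylic acid
Conditions: Me3SnOH (6 equiv), ClCH2CH2Cl, 80 °C; then 1 M HCl wash
Reagents that add atoms: trimethyltin hydroxide, C[Sn](C)(C)O
Why: Organotin-mediated ester hydrolysis delivers hydroxide to the methyl ester under nearly neutral conditions, which spares the aryl sulfonates and avoids a C3 enolate that could open the ring by β-elimination of the phenoxide.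

Step 10
Reactants: 17 the carboxylic acid from step 9
Product: 18 1,3-dioxoisoindolin-2-yl (2S,3S)-2-[2,4-bis(tosyloxy)phenyl]-4-methoxy-6-[2-(4-methoxyphenyl)ethyl]-2,3-dihydro-1-benzofuran-3-carboxylate
Conditions: N-hydroxyphthalimide, i-PrN=C=N-i-Pr, DMAP (cat.), CH2Cl2, rt
Reagents that add atoms: N-hydroxyphthalimide, ON1C(=O)c2ccccc2C1=O
Why: Carbodiimide coupling (Steglich-type esterification) gives the redox-active N-acyloxyphthalimide; the C3 configuration is of no consequence because the centre becomes a radical in step 12.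

Step 11
Reactants: 19 1-bromo-3,5-dimethoxybenzene
Product: 21 (3,5-dimethoxyphenyl)zinc chloride (THF solution, titrated and used directly), via arylmagnesium bromide 20 (not isolated)
Conditions: Mg, LiCl, THF, rt; then ZnCl2 (1 M in THF), 0 °C to rt
Reagents that add atoms: zinc chloride, Cl[Zn]Cl
Why: LiCl-assisted magnesium insertion gives the Grignard reagent, and transmetalation to zinc furnishes a milder aryl donor that tolerates the ester and sulfonate groups of its coupling partner.

Step 12
Reactants: 18 the N-acyloxyphthalimide from step 10; 21 (3,5-dimethoxyphenyl)zinc chloride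
Product: 22 4-{(2S,3S)-3-(3,5-dimethoxyphenyl)-4-methoxy-6-[2-(4-methoxyphenyl)ethyl]-2,3-dihydro-1-benzofuran-2-yl}-1,3-phenylene bis(4-methylbenzenesulfonate)
Conditions: 21 (3 equiv), NiCl2(dme) (20 mol%), 4,4'-di-tert-butyl-2,2'-bipyridine (40 mol%), THF/DMF, rt
Reagents that add atoms: none
Why: In this nickel-catalysed decarboxylative Negishi-type arylation a low-valent arylnickel species transfers one electron to 18, loss of CO2 and phthalimide gives the planar benzylic C3 radical, and this radical is captured and arylated on the face away from ring B, which sets (3S) trans to the C2 aryl group; aryl tosylates should be inert to nickel/bipyridine at room temperature.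

Step 13
Reactants: 22 the bis-tosylate from step 12
Product: 23 4-{(2S,3S)-3-(3,5-dimethoxyphenyl)-4-methoxy-6-[2-(4-methoxyphenyl)ethyl]-2,3-dihydro-1-benzofuran-2-yl}benzene-1,3-diol
Conditions: Mg turnings (excess), MeOH/THF, rt, sonication; then aq. NH4Cl, 1 M HCl
Reagents that add atoms: none
Why: Electron transfer from magnesium in methanol cleaves the S–O bonds of aryl tosylates (dissolving-metal-type reductive desulfonylation) at room temperature without strong base, so the methyl ethers and the benzylic C2–O1 bond remain intact.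

Step 14
Reactants: 23 the resorcinol from step 13
Product: 24 4-{(2S,3S)-3-(3,5-dihydroxyphenyl)-4-hydroxy-6-[2-(4-hydroxyphenyl)ethyl]-2,3-dihydro-1-benzofuran-2-yl}benzene-1,3-diol
Conditions: BBr3 (12 equiv), CH2Cl2, −78 °C to rt; then H2O, 0 °C
Reagents that add atoms: none
Why: Lewis-acid ether cleavage by BBr3 removes the four aryl methyl ethers through bromide attack on the boron-coordinated methyl groups; C3 cannot epimerise and any reversible ionisation at C2 would re-close to the more stable trans ring, so (2S,3S) should be retained.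

Compound list

1 | (E)-3,4',5-trimethoxystilbene | COc1ccc(/C=C/c2cc(OC)cc(OC)c2)cc1 | starting material
2 | 1,3-dimethoxy-5-[2-(4-methoxyphenyl)ethyl]benzene | COc1ccc(CCc2cc(OC)cc(OC)c2)cc1 | intermediate
3 | {2,6-dimethoxy-4-[2-(4-methoxyphenyl)ethyl]phenyl}lithium | COc1ccc(CCc2cc(OC)c([Li])c(OC)c2)cc1 | intermediate
4 | 1-{2,6-dimethoxy-4-[2-(4-methoxyphenyl)ethyl]phenyl}ethan-1-one | COc1ccc(CCc2cc(OC)c(C(C)=O)c(OC)c2)cc1 | intermediate
5 | 1-{2-hydroxy-6-methoxy-4-[2-(4-methoxyphenyl)ethyl]phenyl}ethan-1-one | COc1ccc(CCc2cc(O)c(C(C)=O)c(OC)c2)cc1 | intermediate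
6 | 2,4-dihydroxybenzaldehyde | O=Cc1ccc(O)cc1O | starting material
7 | 4-formyl-1,3-phenylene bis(4-methylbenzenesulfonate) | Cc1ccc(cc1)S(=O)(=O)Oc1ccc(C=O)c(OS(=O)(=O)c2ccc(C)cc2)c1 | intermediate
8 | boron difluoride chelate of chalcone 9 (BF2 bridging the phenol oxygen and the carbonyl oxygen, (E)-alkene) | COc1ccc(CCc2cc(OC)c3c(c2)O[B-](F)(F)[O+]=C3/C=C/c2ccc(OS(=O)(=O)c4ccc(C)cc4)cc2OS(=O)(=O)c2ccc(C)cc2)cc1 | intermediate
9 | 4-[(E)-3-{2-hydroxy-6-methoxy-4-[2-(4-methoxyphenyl)ethyl]phenyl}-3-oxoprop-1-en-1-yl]-1,3-phenylene bis(4-methylbenzenesulfonate) | COc1ccc(CCc2cc(O)c(C(=O)/C=C/c3ccc(OS(=O)(=O)c4ccc(C)cc4)cc3OS(=O)(=O)c3ccc(C)cc3)c(OC)c2)cc1 | intermediate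
10 | 4-{5-methoxy-7-[2-(4-methoxyphenyl)ethyl]-4-oxo-4H-chromen-2-yl}-1,3-phenylene bis(4-methylbenzenesulfonate) | COc1ccc(CCc2cc(OC)c3c(c2)OC(c2ccc(OS(=O)(=O)c4ccc(C)cc4)cc2OS(=O)(=O)c2ccc(C)cc2)=CC3=O)cc1 | intermediate
11 | 4-{(2S)-4-{[diethoxy(methyl)silyl]oxy}-5-methoxy-7-[2-(4-methoxyphenyl)ethyl]-2H-chromen-2-yl}-1,3-phenylene bis(4-methylbenzenesulfonate) | COc1ccc(CCc2cc(OC)c3c(c2)O[C@H](c2ccc(OS(=O)(=O)c4ccc(C)cc4)cc2OS(=O)(=O)c2ccc(C)cc2)C=C3O[Si](C)(OCC)OCC)cc1 | intermediate
12 | 4-{(2S)-5-methoxy-7-[2-(4-methoxyphenyl)ethyl]-4-oxochroman-2-yl}-1,3-phenylene bis(4-methylbenzenesulfonate) | COc1ccc(CCc2cc(OC)c3c(c2)O[C@H](c2ccc(OS(=O)(=O)c4ccc(C)cc4)cc2OS(=O)(=O)c2ccc(C)cc2)CC3=O)cc1 | intermediate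
13 | 4-{(2S)-4,5-dimethoxy-7-[2-(4-methoxyphenyl)ethyl]-2H-chromen-2-yl}-1,3-phenylene bis(4-methylbenzenesulfonate) | COc1ccc(CCc2cc(OC)c3c(c2)O[C@H](c2ccc(OS(=O)(=O)c4ccc(C)cc4)cc2OS(=O)(=O)c2ccc(C)cc2)C=C3OC)cc1 | intermediate
14 | 4-{(2R,3R)-3-[acetoxy(phenyl)-λ3-iodanyl]-4,4,5-trimethoxy-7-[2-(4-methoxyphenyl)ethyl]chroman-2-yl}-1,3-phenylene bis(4-methylbenzenesulfonate); iodine trans to ring B, C2 spatially as in 12 (its descriptor changes only because iodine raises the rank of C3) | COc1ccc(CCc2cc(OC)c3c(c2)O[C@H](c2ccc(OS(=O)(=O)c4ccc(C)cc4)cc2OS(=O)(=O)c2ccc(C)cc2)[C@@H](I(OC(C)=O)c2ccccc2)C3(OC)OC)cc1 | intermediate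
15 | 4-{(2S,3S)-4-methoxy-6-[2-(4-methoxyphenyl)ethyl]-3-(trimethoxymethyl)-2,3-dihydro-1-benzofuran-2-yl}-1,3-phenylene bis(4-methylbenzenesulfonate) (2,3-trans) | COc1ccc(CCc2cc(OC)c3c(c2)O[C@H](c2ccc(OS(=O)(=O)c4ccc(C)cc4)cc2OS(=O)(=O)c2ccc(C)cc2)[C@H]3C(OC)(OC)OC)cc1 | intermediate
16 | methyl (2S,3S)-2-[2,4-bis(tosyloxy)phenyl]-4-methoxy-6-[2-(4-methoxyphenyl)ethyl]-2,3-dihydro-1-benzofuran-3-carboxylate (2,3-trans) | COc1ccc(CCc2cc(OC)c3c(c2)O[C@H](c2ccc(OS(=O)(=O)c4ccc(C)cc4)cc2OS(=O)(=O)c2ccc(C)cc2)[C@H]3C(=O)OC)cc1 | intermediate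
17 | (2S,3S)-2-[2,4-bis(tosyloxy)phenyl]-4-methoxy-6-[2-(4-methoxyphenyl)ethyl]-2,3-dihydro-1-benzofuran-3-carboxylic acid | COc1ccc(CCc2cc(OC)c3c(c2)O[C@H](c2ccc(OS(=O)(=O)c4ccc(C)cc4)cc2OS(=O)(=O)c2ccc(C)cc2)[C@H]3C(=O)O)cc1 | intermediate
18 | 1,3-dioxoisoindolin-2-yl (2S,3S)-2-[2,4-bis(tosyloxy)phenyl]-4-methoxy-6-[2-(4-methoxyphenyl)ethyl]-2,3-dihydro-1-benzofuran-3-carboxylate | COc1ccc(CCc2cc(OC)c3c(c2)O[C@H](c2ccc(OS(=O)(=O)c4ccc(C)cc4)cc2OS(=O)(=O)c2ccc(C)cc2)[C@H]3C(=O)ON2C(=O)c3ccccc3C2=O)cc1 | intermediate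
19 | 1-bromo-3,5-dimethoxybenzene | COc1cc(Br)cc(OC)c1 | starting material
20 | (3,5-dimethoxyphenyl)magnesium bromide | COc1cc([Mg]Br)cc(OC)c1 | intermediate
21 | (3,5-dimethoxyphenyl)zinc chloride | COc1cc([Zn]Cl)cc(OC)c1 | intermediate
22 | 4-{(2S,3S)-3-(3,5-dimethoxyphenyl)-4-methoxy-6-[2-(4-methoxyphenyl)ethyl]-2,3-dihydro-1-benzofuran-2-yl}-1,3-phenylene bis(4-methylbenzenesulfonate) (2,3-trans) | COc1ccc(CCc2cc(OC)c3c(c2)O[C@H](c2ccc(OS(=O)(=O)c4ccc(C)cc4)cc2OS(=O)(=O)c2ccc(C)cc2)[C@H]3c2cc(OC)cc(OC)c2)cc1 | intermediate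
23 | 4-{(2S,3S)-3-(3,5-dimethoxyphenyl)-4-methoxy-6-[2-(4-methoxyphenyl)ethyl]-2,3-dihydro-1-benzofuran-2-yl}benzene-1,3-diol | COc1ccc(CCc2cc(OC)c3c(c2)O[C@H](c2ccc(O)cc2O)[C@H]3c2cc(OC)cc(OC)c2)cc1 | intermediate
24 | 4-{(2S,3S)-3-(3,5-dihydroxyphenyl)-4-hydroxy-6-[2-(4-hydroxyphenyl)ethyl]-2,3-dihydro-1-benzofuran-2-yl}benzene-1,3-diol (2,3-trans) | Oc1ccc(CCc2cc(O)c3c(c2)O[C@H](c2ccc(O)cc2O)[C@H]3c2cc(O)cc(O)c2)cc1 | target

Total step count: 14.
Longest linear sequence: 12 steps (steps 1, 2, 3, 5, 6, 7, 8, 9, 10, 12, 13, 14, from 1 to 24).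

Steps most likely to fail

Step 8. The ring contraction may lose out to migration of ring B from C2 to C3, to dehydrogenation, or to attack of the oxidant on the alkoxy-substituted arenes. Flavone 10 formed by dehydrogenation can be returned to step 7, but the other paths consume material. The fallback makes the same C3–C3a bond by a carbene-based contraction and sets out from flavanone 12. Kinetic enolisation and trifluoroacetylation (LiHMDS, CF3CO2CH2CF3, THF, −78 °C) should give the 3-trifluoroacetyl ketone F1. Detrifluoroacetylative Regitz diazo transfer (MsN3, Et3N, MeCN) should then give the 3-diazo ketone F2. Photochemical Wolff rearrangement in methanol moves the ring A carbon onto C3 and traps the ketene as the methyl ester, expected partly as the cis ester F3, which DBU equilibrates to the trans isomer. The route is rejoined at 16.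

Step 12. The stabilised benzylic C3 radical may dimerise or be reduced before nickel captures it, facial discrimination at C3 may be incomplete, or nickel may insert into an aryl tosylate. The fallback avoids both the organozinc reagent and the activated ester and sets out from acid 17 and aryl bromide 19. Dual photoredox/nickel decarboxylative arylation (Ir[dF(CF3)ppy]2(dtbbpy)PF6, NiCl2(dme), 4,4'-di-tert-butyl-2,2'-bipyridine, Cs2CO3, DMF, blue light) oxidises the carboxylate to the same C3 radical and couples it with the arylnickel bromide formed by oxidative addition. It returns to the route at 22 and makes no new compound (F0).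

Step 7. The ortho-substituted ring B may lower the enantioselectivity of hydride delivery, and the copper enolate may open to the chalcone or be reduced further before it is silylated. The fallback secures C2 by kinetic resolution and sets out from chalcone 9. NaOAc in refluxing ethanol should close the racemic flavanone F4. Asymmetric transfer hydrogenation (RuCl(p-cymene)(TsDPEN), HCO2H/Et3N, the TsDPEN antipode chosen to reduce the 2R ketone) should then convert only the unwanted enantiomer into the cis-(2R,4R)-flavan-4-ol F5, which is removed by chromatography. The unreacted (2S)-ketone is compound 12, where the route is rejoined.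

Further compounds

F1 | step 8 | 4-{(2S)-5-methoxy-7-[2-(4-methoxyphenyl)ethyl]-4-oxo-3-(trifluoroacetyl)chroman-2-yl}-1,3-phenylene bis(4-methylbenzenesulfonate) (C3 epimers/enol) | COc1ccc(CCc2cc(OC)c3c(c2)O[C@H](c2ccc(OS(=O)(=O)c4ccc(C)cc4)cc2OS(=O)(=O)c2ccc(C)cc2)C(C(=O)C(F)(F)F)C3=O)cc1
F2 | step 8 | 4-{(2R)-3-diazo-5-methoxy-7-[2-(4-methoxyphenyl)ethyl]-4-oxochroman-2-yl}-1,3-phenylene bis(4-methylbenzenesulfonate) (C2 spatially as in 12; the descriptor changes with the rank of C3) | COc1ccc(CCc2cc(OC)c3c(c2)O[C@H](c2ccc(OS(=O)(=O)c4ccc(C)cc4)cc2OS(=O)(=O)c2ccc(C)cc2)C(=[N+]=[N-])C3=O)cc1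
F3 | step 8 | methyl (2S,3R)-2-[2,4-bis(tosyloxy)phenyl]-4-methoxy-6-[2-(4-methoxyphenyl)ethyl]-2,3-dihydro-1-benzofuran-3-carboxylate (2,3-cis) | COc1ccc(CCc2cc(OC)c3c(c2)O[C@H](c2ccc(OS(=O)(=O)c4ccc(C)cc4)cc2OS(=O)(=O)c2ccc(C)cc2)[C@@H]3C(=O)OC)cc1
F0 | step 12 | none | none
F4 | step 7 | rac-4-{5-methoxy-7-[2-(4-methoxyphenyl)ethyl]-4-oxochroman-2-yl}-1,3-phenylene bis(4-methylbenzenesulfonate) | COc1ccc(CCc2cc(OC)c3c(c2)OC(c2ccc(OS(=O)(=O)c4ccc(C)cc4)cc2OS(=O)(=O)c2ccc(C)cc2)CC3=O)cc1
F5 | step 7 | 4-{(2R,4R)-4-hydroxy-5-methoxy-7-[2-(4-methoxyphenyl)ethyl]chroman-2-yl}-1,3-phenylene bis(4-methylbenzenesulfonate) (2,4-cis) | COc1ccc(CCc2cc(OC)c3c(c2)O[C@@H](c2ccc(OS(=O)(=O)c4ccc(C)cc4)cc2OS(=O)(=O)c2ccc(C)cc2)C[C@H]3O)cc1
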